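The run lasts 50 min, and the question is how long the chains are by then in flasks alpha and zeta, which differ in protic impurity.

| setting | alpha | zeta |
|---|---|---|
| first end groups | 0.020 M | 0.020 M |
| second end groups | 0.0196 M | 0.0196 M |
| protic impurity | 6.00 mM | 12.0 mM |
| time | 50 min | 50 min |

- which of the two ends with the longer chains by the average number of monomer units in a chain (unreacted monomers counted as chains of one) ("neither" if they lie within 10%) (alpha / zeta / neither)
- average number of monomer units in a chain (unreacted monomers counted as chains of one) at the end, alpha
- average number of monomer units in a chain (unreacted monomers counted as chains of one) at the end, zeta

- each molecule carries two end groups: a chain counts once for every two ends that are left, dead ends included; the units are half of the end groups of the two monomers charged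
- run time (alpha): 50 min

    first end groups + second end groups ⇌ links + released group (K1 = 2.0, k1 = 0.84 M⁻¹ s⁻¹)
    released group → by-product carried off (k2 = 0.0021 s⁻¹)
    first end groups + protic impurity → quenched substrate (k3 = 0.16 M⁻¹ s⁻¹)

*How do you count a chain length here?* As ends charged over ends left. The starting c(first end groups) and c(second end groups) add up to 39.6 mM, the ends charged, the same in alpha and zeta. Each link removes two ends, while a quenched end stays as a dead end, so ends left are ends charged minus twice c(links).

*Where does step 1 go first?* Its forward half-life in alpha, 0.70 min, is shorter than the 5.5 min of released group, so I take the balance first. Ignoring the impurity, I reckon c(links) at that balance as 11.6 mM, a length of 2.41.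

*But released group leaves. How far do links go then?* The run is longer than the half-life of released group, so I expect links to keep forming. I take first end groups as the limiting reagent and as consumed. Then ends left equal twice c(quenched substrate) minus the difference in charges. Unequal end groups alone give a length of 99.0, so I must reckon the quenching.

*How?* Step 3 integrates to c(protic impurity) = charge × exp(−k3 ∫c(first end groups) dt). After the balance, first end groups and released group drain together through step 2, which makes the integral about 6.67 M·s. My reckoning neglects the impurity's own pull on first end groups, so it leaves 34.4% of the impurity in both flasks. That gives 5.30 for alpha and 2.58 for zeta.

The forecast also names alpha, but with 4.4 for alpha, lower than mine, and 2.8 for zeta, higher than mine. Its ground: “the doubled impurity in zeta clearly gives shorter chains”.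

The simulation gives alpha: 4.20 in alpha, longer than the 2.84 in zeta.

The gap comes from the difference in protic impurity: with that difference taken away, zeta gives 4.20 in place of 2.84. Of the same ends charged, alpha has 9.43 mM left at the end, and zeta has more, 13.9 mM. In a further flask like alpha but with 0.080 M of first end groups, the ends charged are 99.6 mM and c(links) is 19.6 mM, so its length is 1.65.

All constants are invented; the run is a simulation.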